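Ring B is closed at C6–C7 by a 6-endo radical cyclisation. A C7 radical flanked by the C8 carbonyl attacks C6, the only accessible end of an exocyclic C5=C6 methylene that is locked between the quaternary carbons C4 and C10 of ring A; hydrogen transfer to the resulting C5 radical, anti to the axial C10 and C4 methyl groups, sets the trans ring fusion in the same operation. The precursor is a monocyclic bromomethyl ketone made by an Ireland–Claisen rearrangement, which forms C9–C10, quaternary C10 and the methylene. C2, set by catalytic transfer hydrogenation, relays C10, C5 and C9; the C8 ketone later becomes the C8=C17 methylene.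

Key step: step 9

Assumption: labdane numbering is used for all intermediates (ring A: C1–C5 and C10; ring B: C5–C10; C17 the exocyclic methylene carbon; C11–C16 the side chain), and the sense of induction in step 1 is assigned by analogy with aryl alkyl ketones.

Step 1
Reactants: 1 ketoisophorone (2,6,6-trimethylcyclohex-2-ene-1,4-dione)
Product: 2 (4R)-4-hydroxy-2,6,6-trimethylcyclohex-2-en-1-one ((R)-phorenol)
Conditions: RuCl(p-cymene)[(R,R)-TsDPEN] (1 mol%), HCO2H/Et3N (5:2), CH2Cl2, rt
Reagents that add atoms: none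
Why: Noyori asymmetric transfer hydrogenation: the Ru–H/N–H catalyst should reduce only the unhindered ring carbonyl flanked by CH= and CH2 (the other lies between the quaternary carbon and the methyl-bearing alkene carbon), and the (R,R)-ligand should distinguish the alkenyl flank from the CH2 flank as it does aryl from alkyl, setting the (R)-carbinol that becomes C2 of the target.

Step 2
Reactants: 2 (4R)-4-hydroxy-2,6,6-trimethylcyclohex-2-en-1-one
Product: 3 (4R)-4-{[tert-butyl(dimethyl)silyl]oxy}-2,6,6-trimethylcyclohex-2-en-1-one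
Conditions: TBSCl, imidazole, DMF, rt
Reagents that add atoms: tert-butyldimethylsilyl chloride (TBSCl), CC(C)(C)[Si](C)(C)Cl
Why: standard silylation of a secondary alcohol; the silyl ether should survive the hydride, organolithium, radical and ylide conditions that follow and leaves together with the ester group in step 13.

Step 3
Reactants: 3 (4R)-4-{[tert-butyl(dimethyl)silyl]oxy}-2,6,6-trimethylcyclohex-2-en-1-one
Product: 5 (4S)-4-{[tert-butyl(dimethyl)silyl]oxy}-2,6,6-trimethylcyclohex-1-en-1-yl trifluoromethanesulfonate, via lithium enolate 4 (not isolated)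
Conditions: LiBH(s-Bu)3, THF, −78 °C; then PhNTf2, −78 °C to rt
Reagents that add atoms: N-phenylbis(trifluoromethanesulfonimide) (PhNTf2), O=S(=O)(N(c1ccccc1)S(=O)(=O)C(F)(F)F)C(F)(F)F; lithium tri-sec-butylborohydride (supplies only the lithium of 4), [Li+].CCC(C)[BH-](C(C)CC)C(C)CC
Why: conjugate reduction with the hindered borohydride (1,2-attack is blocked by the gem-dimethyl carbon and the α-methyl group) should give only the tetrasubstituted enolate 4, which PhNTf2 sulfonylates on oxygen (reductive enol triflate formation); the former enone β-carbon becomes C1.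

Step 4
Reactants: 5 (4S)-4-{[tert-butyl(dimethyl)silyl]oxy}-2,6,6-trimethylcyclohex-1-en-1-yl trifluoromethanesulfonate
Product: 6 [(4S)-4-{[tert-butyl(dimethyl)silyl]oxy}-2,6,6-trimethylcyclohex-1-en-1-yl]methanol
Conditions: Bu3SnCH2OH, Pd(PPh3)4 (10 mol%), LiCl, 1,4-dioxane, 100 °C
Reagents that add atoms: (tributylstannyl)methanol, CCCC[Sn](CCCC)(CCCC)CO
Why: Migita–Kosugi–Stille coupling: oxidative addition of the enol triflate to zerovalent palladium (chloride from LiCl stabilises the vinylpalladium species) and transfer of the hydroxymethyl group from tin install C6 as the allylic alcohol needed for the sigmatropic step.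

Step 5
Reactants: 6 [(4S)-4-{[tert-butyl(dimethyl)silyl]oxy}-2,6,6-trimethylcyclohex-1-en-1-yl]methanol; 7 hex-5-ynoic acid
Product: 8 [(4S)-4-{[tert-butyl(dimethyl)silyl]oxy}-2,6,6-trimethylcyclohex-1-en-1-yl]methyl hex-5-ynoate
Conditions: DCC, DMAP (cat.), CH2Cl2, 0 °C to rt
Reagents that add atoms: none
Why: Steglich esterification (carbodiimide activation, acyl transfer by DMAP) of the primary allylic alcohol under neutral conditions that do not ionise it.

Step 6
Reactants: 8 [(4S)-4-{[tert-butyl(dimethyl)silyl]oxy}-2,6,6-trimethylcyclohex-1-en-1-yl]methyl hex-5-ynoate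
Product: 11 (2R)-2-[(1R,5R)-5-{[tert-butyl(dimethyl)silyl]oxy}-1,3,3-trimethyl-2-methylidenecyclohexyl]-6-(trimethylsilyl)hex-5-ynoic acid, via silyl ketene acetal 9 (not isolated), via trimethylsilyl ester 10 (not isolated)
Conditions: LiN(i-Pr)2 (2.3 equiv), THF/DMPU, −78 °C; Me3SiCl (2.5 equiv); −78 °C to 60 °C; then dilute HCl
Reagents that add atoms: chlorotrimethylsilane (Me3SiCl), C[Si](C)(C)Cl
Why: Ireland–Claisen rearrangement: LiN(i-Pr)2 in THF/DMPU should form the (Z)-silyl ketene acetal 9 (the lithium acetylide is C-silylated in the same flask), and its chair [3,3] shift should form the C9–C10 bond axially on the half-chair that keeps the C2 silyloxy group equatorial, that is on the ring face anti to that group (the face also preferred by electrophiles on 3-oxygenated β-ionone rings), so that quaternary C10, the C9 centre (chain equatorial in the chair) and the exocyclic C5=C6 methylene arise together.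

Step 7
Reactants: 11 (2R)-2-[(1R,5R)-5-{[tert-butyl(dimethyl)silyl]oxy}-1,3,3-trimethyl-2-methylidenecyclohexyl]-6-(trimethylsilyl)hex-5-ynoic acid
Product: 12 (3R)-3-[(1R,5R)-5-{[tert-butyl(dimethyl)silyl]oxy}-1,3,3-trimethyl-2-methylidenecyclohexyl]-7-(trimethylsilyl)hept-6-yn-2-one
Conditions: MeLi (3.5 equiv), Et2O, 0 °C; then aq. NH4Cl
Reagents that add atoms: methyllithium, [Li]C
Why: methyllithium adds once to the lithium carboxylate and the dilithium gem-diolate survives until work-up (conversion of a carboxylic acid into a methyl ketone), while the silylalkyne should not be cleaved by MeLi in ether at 0 °C.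

Step 8
Reactants: 12 (3R)-3-[(1R,5R)-5-{[tert-butyl(dimethyl)silyl]oxy}-1,3,3-trimethyl-2-methylidenecyclohexyl]-7-(trimethylsilyl)hept-6-yn-2-one
Product: 14 (3R)-1-bromo-3-[(1R,5R)-5-{[tert-butyl(dimethyl)silyl]oxy}-1,3,3-trimethyl-2-methylidenecyclohexyl]-7-(trimethylsilyl)hept-6-yn-2-one, via silyl enol ether 13 (not isolated)
Conditions: LiN(i-Pr)2 (1.1 equiv), Me3SiCl, THF, −78 °C; then NBS, −78 °C to 0 °C
Reagents that add atoms: N-bromosuccinimide (NBS), O=C1CCC(=O)N1Br; chlorotrimethylsilane (supplies only the silyl group of 13), C[Si](C)(C)Cl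
Why: kinetic deprotonation should take only the methyl group (C7), because the other α-position is the C9 methine beside quaternary C10, and the trimethylsilyl enol ether 13 is brominated by NBS at low temperature faster than either alkene or the alkyne (halogenation of a silyl enol ether).

Step 9
Reactants: 14 (3R)-1-bromo-3-[(1R,5R)-5-{[tert-butyl(dimethyl)silyl]oxy}-1,3,3-trimethyl-2-methylidenecyclohexyl]-7-(trimethylsilyl)hept-6-yn-2-one
Product: 15 (2R,5S,9R,10S)-2-{[tert-butyl(dimethyl)silyl]oxy}-14-(trimethylsilyl)-15,16,17-trinorlabd-13-yn-8-one (trans-fused decalone; 2β-silyloxy; 5α-H; 9α-H; 10β-methyl)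
Conditions: Bu3SnH (1.2 equiv), AIBN (0.2 equiv), syringe pump, benzene (0.005 M), 80 °C
Reagents that add atoms: none
Why: Bu3Sn• abstracts bromine from 14 to give an electrophilic α-keto radical at C7, which adds to C6, the unsubstituted terminus of the electron-rich 1,1-disubstituted C5=C6 alkene, and the tertiary C5 radical so formed takes hydrogen from Bu3SnH and carries the chain. The closest known reaction type is the tin hydride-mediated cyclisation of α-halomethyl ketones onto alkenes (2-oxohex-5-enyl radicals), which prefer the endo mode. Ring B is closed by 6-endo-trig attack (C6–C7); the 5-exo alternative would have to bond C7 to C5, a carbon wedged between the quaternary centres C4 and C10. The new stereocentre C5 is controlled by the axial methyl groups on C10 and C4, which shield the β-face of the C5 radical, so hydrogen should be delivered axially from the α-face to give the trans-decalin; C9 is carried over from step 6 and is also the thermodynamically favoured equatorial epimer next to the ketone. The step needs cyclisation to outrun direct reduction of the C7 radical, which slow addition of the hydride at high dilution and the Thorpe–Ingold effect of quaternary C10 should secure.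

Step 10
Reactants: 15 (2R,5S,9R,10S)-2-{[tert-butyl(dimethyl)silyl]oxy}-14-(trimethylsilyl)-15,16,17-trinorlabd-13-yn-8-one
Product: 16 (2R,5S,9S,10S)-2-{[tert-butyl(dimethyl)silyl]oxy}-14-(trimethylsilyl)-15,16-dinorlabd-8(17)-en-13-yne
Conditions: Ph3PCH3Br, KOt-Bu, toluene, 90 °C
Reagents that add atoms: methyltriphenylphosphonium bromide, C[P+](c1ccccc1)(c1ccccc1)c1ccccc1.[Br-]
Why: Wittig methylenation with the non-stabilised ylide converts the C8 ketone into the C8=C17 methylene, and C9, although α to the ketone, already carries the thermodynamically preferred equatorial side chain and should not be eroded by the basic ylide.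

Step 11
Reactants: 16 (2R,5S,9S,10S)-2-{[tert-butyl(dimethyl)silyl]oxy}-14-(trimethylsilyl)-15,16-dinorlabd-8(17)-en-13-yne
Product: 18 2-(trimethylsilyl)ethyl (2R,5S,9S,10S)-2-{[tert-butyl(dimethyl)silyl]oxy}-16-norlabd-8(17)-en-13-yn-15-oate, via lithium acetylide 17 (not isolated)
Conditions: MeLi·LiBr, THF, rt; then ClCO2CH2CH2SiMe3, −78 °C
Reagents that add atoms: 2-(trimethylsilyl)ethyl chloroformate, C[Si](C)(C)CCOC(Cl)=O; methyllithium (supplies only the lithium of 17), [Li]C
Why: MeLi·LiBr attacks silicon and releases the lithium acetylide 17 (any alkyne desilylated by alkoxide in step 10 is simply deprotonated to the same species), which is acylated by the chloroformate (alkoxycarbonylation of an acetylide).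

Step 12
Reactants: 18 2-(trimethylsilyl)ethyl (2R,5S,9S,10S)-2-{[tert-butyl(dimethyl)silyl]oxy}-16-norlabd-8(17)-en-13-yn-15-oate
Product: 20 2-(trimethylsilyl)ethyl (2R,5S,9S,10S,13Z)-2-{[tert-butyl(dimethyl)silyl]oxy}labda-8(17),13-dien-15-oate, via vinylcuprate 19 (not isolated)
Conditions: Me2CuLi (from CuI and 2 MeLi), THF, −78 °C; then MeOH, −78 °C
Reagents that add atoms: lithium dimethylcuprate, [Li+].C[Cu-]C
Why: conjugate addition of the cuprate to the ynoate is a syn carbocupration, so CH3 and copper end up cis in vinylcuprate 19, and protonation at −78 °C with retention should give the (13Z)-enoate in which C12 and the ester group are cis.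

Step 13
Reactants: 20 2-(trimethylsilyl)ethyl (2R,5S,9S,10S,13Z)-2-{[tert-butyl(dimethyl)silyl]oxy}labda-8(17),13-dien-15-oate
Product: 21 (2R,5S,9S,10S,13Z)-2-hydroxylabda-8(17),13-dien-15-oic acid
Conditions: Bu4NF (5 equiv), THF, rt to 50 °C; then 1 M HCl, 0 °C
Reagents that add atoms: none
Why: fluoride removes both silicon-based groups in one operation, the silyl ether by attack at silicon and the 2-(trimethylsilyl)ethyl ester by β-elimination of ethylene, without touching the alkenes.

Step 14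
Reactants: 21 (2R,5S,9S,10S,13Z)-2-hydroxylabda-8(17),13-dien-15-oic acid
Product: 23 (2R,5S,9S,10S,13Z)-2-acetoxylabda-8(17),13-dien-15-oic acid (CNP0255148.1), via mixed anhydride 22 (not isolated)
Conditions: Ac2O, DMAP, pyridine, rt; then H2O/THF, NaHCO3
Reagents that add atoms: acetic anhydride, CC(=O)OC(C)=O
Why: DMAP-catalysed acetylation of the axial 2β-hydroxyl group; the carboxyl group is converted for a time into mixed anhydride 22, which water cleaves at its acetyl carbonyl during work-up.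

Compound list
1 | ketoisophorone (2,6,6-trimethylcyclohex-2-ene-1,4-dione) | CC1=CC(=O)CC(C)(C)C1=O | starting material
2 | (4R)-4-hydroxy-2,6,6-trimethylcyclohex-2-en-1-one ((R)-phorenol) | CC1(C)C[C@@H](O)C=C(C)C1=O | intermediate
3 | (4R)-4-{[tert-butyl(dimethyl)silyl]oxy}-2,6,6-trimethylcyclohex-2-en-1-one | CC1(C)C[C@@H](O[Si](C)(C)C(C)(C)C)C=C(C)C1=O | intermediate
4 | lithium (4S)-4-{[tert-butyl(dimethyl)silyl]oxy}-2,6,6-trimethylcyclohex-1-en-1-olate (lithium enolate) | CC1(C)C[C@@H](O[Si](C)(C)C(C)(C)C)CC(C)=C1O[Li] | intermediate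
5 | (4S)-4-{[tert-butyl(dimethyl)silyl]oxy}-2,6,6-trimethylcyclohex-1-en-1-yl trifluoromethanesulfonate | CC1(C)C[C@@H](O[Si](C)(C)C(C)(C)C)CC(C)=C1OS(=O)(=O)C(F)(F)F | intermediate
6 | [(4S)-4-{[tert-butyl(dimethyl)silyl]oxy}-2,6,6-trimethylcyclohex-1-en-1-yl]methanol | CC1(C)C[C@@H](O[Si](C)(C)C(C)(C)C)CC(C)=C1CO | intermediate
7 | hex-5-ynoic acid | C#CCCCC(=O)O | starting material
8 | [(4S)-4-{[tert-butyl(dimethyl)silyl]oxy}-2,6,6-trimethylcyclohex-1-en-1-yl]methyl hex-5-ynoate | CC1(C)C[C@@H](O[Si](C)(C)C(C)(C)C)CC(C)=C1COC(=O)CCCC#C | intermediate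
9 | (Z)-1-{[(4S)-4-{[tert-butyl(dimethyl)silyl]oxy}-2,6,6-trimethylcyclohex-1-en-1-yl]methoxy}-1-(trimethylsilyloxy)-6-(trimethylsilyl)hex-1-en-5-yne (silyl ketene acetal) | CC1(C)C[C@@H](O[Si](C)(C)C(C)(C)C)CC(C)=C1CO/C(O[Si](C)(C)C)=C/CCC#C[Si](C)(C)C | intermediate
10 | trimethylsilyl (2R)-2-[(1R,5R)-5-{[tert-butyl(dimethyl)silyl]oxy}-1,3,3-trimethyl-2-methylidenecyclohexyl]-6-(trimethylsilyl)hex-5-ynoate | C=C1C(C)(C)C[C@@H](O[Si](C)(C)C(C)(C)C)C[C@]1(C)[C@@H](CCC#C[Si](C)(C)C)C(=O)O[Si](C)(C)C | intermediate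
11 | (2R)-2-[(1R,5R)-5-{[tert-butyl(dimethyl)silyl]oxy}-1,3,3-trimethyl-2-methylidenecyclohexyl]-6-(trimethylsilyl)hex-5-ynoic acid | C=C1C(C)(C)C[C@@H](O[Si](C)(C)C(C)(C)C)C[C@]1(C)[C@@H](CCC#C[Si](C)(C)C)C(=O)O | intermediate
12 | (3R)-3-[(1R,5R)-5-{[tert-butyl(dimethyl)silyl]oxy}-1,3,3-trimethyl-2-methylidenecyclohexyl]-7-(trimethylsilyl)hept-6-yn-2-one | C=C1C(C)(C)C[C@@H](O[Si](C)(C)C(C)(C)C)C[C@]1(C)[C@@H](CCC#C[Si](C)(C)C)C(C)=O | intermediate
13 | (3R)-3-[(1R,5R)-5-{[tert-butyl(dimethyl)silyl]oxy}-1,3,3-trimethyl-2-methylidenecyclohexyl]-2-(trimethylsilyloxy)-7-(trimethylsilyl)hept-1-en-6-yne (silyl enol ether) | C=C1C(C)(C)C[C@@H](O[Si](C)(C)C(C)(C)C)C[C@]1(C)[C@@H](CCC#C[Si](C)(C)C)C(=C)O[Si](C)(C)C | intermediate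
14 | (3R)-1-bromo-3-[(1R,5R)-5-{[tert-butyl(dimethyl)silyl]oxy}-1,3,3-trimethyl-2-methylidenecyclohexyl]-7-(trimethylsilyl)hept-6-yn-2-one | C=C1C(C)(C)C[C@@H](O[Si](C)(C)C(C)(C)C)C[C@]1(C)[C@@H](CCC#C[Si](C)(C)C)C(=O)CBr | intermediate
15 | (2R,5S,9R,10S)-2-{[tert-butyl(dimethyl)silyl]oxy}-14-(trimethylsilyl)-15,16,17-trinorlabd-13-yn-8-one | O=C1CC[C@H]2C(C)(C)C[C@@H](O[Si](C)(C)C(C)(C)C)C[C@]2(C)[C@H]1CCC#C[Si](C)(C)C | intermediate
16 | (2R,5S,9S,10S)-2-{[tert-butyl(dimethyl)silyl]oxy}-14-(trimethylsilyl)-15,16-dinorlabd-8(17)-en-13-yne | C=C1CC[C@H]2C(C)(C)C[C@@H](O[Si](C)(C)C(C)(C)C)C[C@]2(C)[C@H]1CCC#C[Si](C)(C)C | intermediate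
17 | lithium acetylide of (2R,5S,9S,10S)-2-{[tert-butyl(dimethyl)silyl]oxy}-15,16-dinorlabd-8(17)-en-13-yne (C14–Li) | C=C1CC[C@H]2C(C)(C)C[C@@H](O[Si](C)(C)C(C)(C)C)C[C@]2(C)[C@H]1CCC#C[Li] | intermediate
18 | 2-(trimethylsilyl)ethyl (2R,5S,9S,10S)-2-{[tert-butyl(dimethyl)silyl]oxy}-16-norlabd-8(17)-en-13-yn-15-oate | C=C1CC[C@H]2C(C)(C)C[C@@H](O[Si](C)(C)C(C)(C)C)C[C@]2(C)[C@H]1CCC#CC(=O)OCC[Si](C)(C)C | intermediate
19 | lithium methyl(vinyl)cuprate formed by syn addition to 18 (copper on C14 cis to the new C16 methyl) | C=C1CC[C@H]2C(C)(C)C[C@@H](O[Si](C)(C)C(C)(C)C)C[C@]2(C)[C@H]1CC/C(C)=C(\C(=O)OCC[Si](C)(C)C)[Cu-]C.[Li+] | intermediate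
20 | 2-(trimethylsilyl)ethyl (2R,5S,9S,10S,13Z)-2-{[tert-butyl(dimethyl)silyl]oxy}labda-8(17),13-dien-15-oate | C=C1CC[C@H]2C(C)(C)C[C@@H](O[Si](C)(C)C(C)(C)C)C[C@]2(C)[C@H]1CC/C(C)=C\C(=O)OCC[Si](C)(C)C | intermediate
21 | (2R,5S,9S,10S,13Z)-2-hydroxylabda-8(17),13-dien-15-oic acid | C=C1CC[C@H]2C(C)(C)C[C@@H](O)C[C@]2(C)[C@H]1CC/C(C)=C\C(=O)O | intermediate
22 | acetic (2R,5S,9S,10S,13Z)-2-acetoxylabda-8(17),13-dien-15-oic anhydride (mixed anhydride) | C=C1CC[C@H]2C(C)(C)C[C@@H](OC(C)=O)C[C@]2(C)[C@H]1CC/C(C)=C\C(=O)OC(C)=O | intermediate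
23 | (2R,5S,9S,10S,13Z)-2-acetoxylabda-8(17),13-dien-15-oic acid (CNP0255148.1) | C=C1CC[C@H]2C(C)(C)C[C@@H](OC(C)=O)C[C@]2(C)[C@H]1CC/C(C)=C\C(=O)O | target

Total step count: 14
Longest linear sequence: 14 steps (1 to 23; 7 is used as bought)

Steps most likely to fail

Step 6. The remote C2 silyloxy group may discriminate poorly between the two faces of C10, or part of the rearrangement may pass through a boat transition state; the former would lower the configurational purity at C10, on which C5 and C9 depend. The fallback replaces substrate control by reagent control. Ester 8 is converted with the C2-symmetric bromoborane (4R,5R)-2-bromo-4,5-diphenyl-1,3-bis(p-tolylsulfonyl)-1,3,2-diazaborolidine (or its antipode, whichever reinforces the substrate) and i-Pr2NEt in CH2Cl2 at −78 °C into a chiral boron enolate, which rearranges on warming to rt (enantioselective boron ester-enolate Claisen rearrangement). Aqueous work-up should give (2R)-2-[(1R,5R)-5-{[tert-butyl(dimethyl)silyl]oxy}-1,3,3-trimethyl-2-methylidenecyclohexyl]hex-5-ynoic acid F1. C-Silylation of its alkyne (n-BuLi 2.1 equiv, THF, −78 °C; Me3SiCl; dilute HCl) comes back to acid 11.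

Step 9. The C7 radical may be reduced before it cyclises, may take the propargylic hydrogen from C12 by 1,5-transfer, or may add to the silylalkyne; hydrogen delivery at C5 may also be unselective. The fallback closes the same bond by polar chemistry, setting out from methyl ketone 12.
- Epoxidation of the exocyclic alkene (mCPBA, NaHCO3, CH2Cl2, 0 °C) should give the spiro-epoxide (3R)-3-[(4R,6R)-6-{[tert-butyl(dimethyl)silyl]oxy}-4,8,8-trimethyl-1-oxaspiro[2.5]octan-4-yl]-7-(trimethylsilyl)hept-6-yn-2-one F2 (either configuration at the spiro carbon).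
- BF3·OEt2 (CH2Cl2, −78 °C) induces the Meinwald rearrangement with hydride shift from C6 to C5 and should give the keto aldehyde (1S,2S,4R)-4-{[tert-butyl(dimethyl)silyl]oxy}-2,6,6-trimethyl-2-[(3R)-2-oxo-7-(trimethylsilyl)hept-6-yn-3-yl]cyclohexane-1-carbaldehyde F3.
- Intramolecular aldol condensation (piperidinium acetate, benzene, reflux) forms C6=C7 and should give the enone (2R,5S,9R,10S)-2-{[tert-butyl(dimethyl)silyl]oxy}-14-(trimethylsilyl)-15,16,17-trinorlabd-6-en-13-yn-8-one F4, in which C5, now γ to the carbonyl, can equilibrate to the trans ring fusion.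
- Conjugate reduction with [(Ph3P)CuH]6 (benzene, rt) comes back to ketone 15.

Step 4. Oxidative addition and transmetalation may be slow at the tetrasubstituted triflate beside the gem-dimethyl carbon, so that reduction of the triflate and loss of the stannane compete with coupling. The fallback installs C6 by carbonylation and reduction. Triflate 5 with Pd(OAc)2, 1,3-bis(diphenylphosphino)propane, CO (1 atm), MeOH and Et3N in DMF at 70 °C should give methyl (4S)-4-{[tert-butyl(dimethyl)silyl]oxy}-2,6,6-trimethylcyclohex-1-ene-1-carboxylate F5. Reduction with i-Bu2AlH (CH2Cl2, −78 °C) comes back to allylic alcohol 6.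

Further compounds
F1 | step 6 | (2R)-2-[(1R,5R)-5-{[tert-butyl(dimethyl)silyl]oxy}-1,3,3-trimethyl-2-methylidenecyclohexyl]hex-5-ynoic acid | C=C1C(C)(C)C[C@@H](O[Si](C)(C)C(C)(C)C)C[C@]1(C)[C@@H](CCC#C)C(=O)O
F2 | step 9 | (3R)-3-[(4R,6R)-6-{[tert-butyl(dimethyl)silyl]oxy}-4,8,8-trimethyl-1-oxaspiro[2.5]octan-4-yl]-7-(trimethylsilyl)hept-6-yn-2-one | O1CC12C(C)(C)C[C@@H](O[Si](C)(C)C(C)(C)C)C[C@]2(C)[C@@H](CCC#C[Si](C)(C)C)C(C)=O
F3 | step 9 | (1S,2S,4R)-4-{[tert-butyl(dimethyl)silyl]oxy}-2,6,6-trimethyl-2-[(3R)-2-oxo-7-(trimethylsilyl)hept-6-yn-3-yl]cyclohexane-1-carbaldehyde | O=C[C@H]1C(C)(C)C[C@@H](O[Si](C)(C)C(C)(C)C)C[C@]1(C)[C@@H](CCC#C[Si](C)(C)C)C(C)=O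
F4 | step 9 | (2R,5S,9R,10S)-2-{[tert-butyl(dimethyl)silyl]oxy}-14-(trimethylsilyl)-15,16,17-trinorlabd-6-en-13-yn-8-one | O=C1C=C[C@H]2C(C)(C)C[C@@H](O[Si](C)(C)C(C)(C)C)C[C@]2(C)[C@H]1CCC#C[Si](C)(C)C
F5 | step 4 | methyl (4S)-4-{[tert-butyl(dimethyl)silyl]oxy}-2,6,6-trimethylcyclohex-1-ene-1-carboxylate | CC1(C)C[C@@H](O[Si](C)(C)C(C)(C)C)CC(C)=C1C(=O)OC
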